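**Retrosynthetic overview**
- The target is the 3'-O-debenzylated form of a benzyl-protected flavone; the benzyl ether is removed last by hydrogenolysis.
- Ring C (the 4-pyranone) is the only ring built, and it is closed last, by I2/DMSO oxidative cyclisation of a 2'-hydroxychalcone. Rings A and B are bought as benzenes.
- The chalcone Cα–Cβ bond comes from an intermolecular Claisen–Schmidt aldol condensation of 2'-hydroxy-3',4',5'-trimethoxyacetophenone with 3-benzyloxy-4,5-dimethoxybenzaldehyde.
- The ring A ketone comes from 2,3,4-trimethoxybenzaldehyde (Baeyer–Villiger to the phenol, then ortho-acetylation). The ring B aldehyde comes from 5-bromovanillin (hydroxylation, selective 4-O-methylation, benzylation).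

Assumption: the target has no stereocentre and is achiral, so there is no enantiomer to select; the route is matched to the SMILES as drawn.

**Step 1**
Reactants: 1 2,3,4-trimethoxybenzaldehyde
Product: 3 2,3,4-trimethoxyphenol, via aryl formate 2 (not isolated)
Conditions: mCPBA (1.3 equiv), CH2Cl2, 0 °C to rt, 12 h; aq Na2SO3/NaHCO3 wash; then K2CO3 (0.2 equiv), MeOH, rt, 1 h
Reagents that add atoms: mCPBA, O=C(OO)c1cccc(Cl)c1
Why: Baeyer–Villiger (Dakin-type) oxidation in which the electron-rich trimethoxyphenyl group migrates in preference to hydride, after which the labile aryl formate is transesterified by methanol to free the phenol; no stereocentre is formed.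

**Step 2**
Reactants: 3 2,3,4-trimethoxyphenol
Product: 5 1-(2-hydroxy-3,4,5-trimethoxyphenyl)ethan-1-one, via aryl acetate 4 (not isolated)
Conditions: AcOH (solvent), BF3·OEt2 (3 equiv), 90 °C, 3 h; then H2O, extraction
Reagents that add atoms: acetic acid, CC(=O)O
Why: BF3-promoted O-acetylation followed by Fries rearrangement (Nencki-type ortho-acylation), in which the position para to the phenol oxygen is blocked by OMe so the acetyl group goes to the only free ortho carbon and gives the chelated o-hydroxy ketone, BF3 being too mild to cleave the methyl ethers.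

**Step 3**
Reactants: 6 5-bromovanillin (3-bromo-4-hydroxy-5-methoxybenzaldehyde)
Product: 7 3,4-dihydroxy-5-methoxybenzaldehyde
Conditions: NaOH (8 equiv), Cu powder (5 mol %), H2O, reflux, N2, 24 h; then HCl to pH 2, EtOAc extraction
Reagents that add atoms: sodium hydroxide, [Na+].[OH-]
Why: Copper-catalysed Ullmann-type hydroxylation of the aryl bromide by hydroxide, a classical scalable conversion of 5-bromovanillin that is run under N2 because the catechol dianion is air-sensitive.

**Step 4**
Reactants: 7 3,4-dihydroxy-5-methoxybenzaldehyde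
Product: 8 3-hydroxy-4,5-dimethoxybenzaldehyde
Conditions: Me2SO4 (1.05 equiv), Na2CO3 (1.1 equiv), acetone, reflux, 6 h
Reagents that add atoms: dimethyl sulfate, COS(=O)(=O)OC
Why: Regioselective Williamson methylation, since the 4-OH is para to the formyl group and clearly the more acidic, so one equivalent of weak base forms and methylates only the 4-phenoxide and leaves the 3-OH free.

**Step 5**
Reactants: 8 3-hydroxy-4,5-dimethoxybenzaldehyde
Product: 9 3-(benzyloxy)-4,5-dimethoxybenzaldehyde
Conditions: BnBr (1.2 equiv), K2CO3 (2 equiv), DMF, 60 °C, 4 h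
Reagents that add atoms: benzyl bromide, BrCc1ccccc1
Why: Williamson ether synthesis on the only remaining phenol, giving a benzyl ether that survives the strong base of step 6 and the I2/DMSO of step 7 and can be removed without touching the methyl ethers.

**Step 6**
Reactants: 5 1-(2-hydroxy-3,4,5-trimethoxyphenyl)ethan-1-one; 9 3-(benzyloxy)-4,5-dimethoxybenzaldehyde
Product: 11 (E)-3-[3-(benzyloxy)-4,5-dimethoxyphenyl]-1-(2-hydroxy-3,4,5-trimethoxyphenyl)prop-2-en-1-one, via aldol adduct 10 (not isolated)
Conditions: KOH (50 % aq, 5 equiv), EtOH, 0 °C to rt, 36 h; then cold 1 M HCl, filtration, recrystallisation from EtOH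
Reagents that add atoms: none
Why: Claisen–Schmidt crossed aldol condensation in which the enolate of the only enolisable partner 5 adds to the non-enolisable aldehyde 9 and the β-hydroxy ketone loses water by E1cB, so the racemic carbinol centre of 10 disappears and the alkene forms as the thermodynamically favoured E isomer.

**Step 7**
Reactants: 11 (E)-3-[3-(benzyloxy)-4,5-dimethoxyphenyl]-1-(2-hydroxy-3,4,5-trimethoxyphenyl)prop-2-en-1-one
Product: 13 2-[3-(benzyloxy)-4,5-dimethoxyphenyl]-6,7,8-trimethoxy-4H-chromen-4-one, via flavanone 12 (not isolated)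
Conditions: I2 (10 mol %), DMSO, 130 °C, 3 h; then aq Na2S2O3, filtration, recrystallisation
Reagents that add atoms: none
Why: Iodine-catalysed oxidative cyclisation in which intramolecular oxa-Michael addition of the 2'-phenol gives the flavanone and the I2/DMSO couple (DMSO as terminal oxidant) dehydrogenates it to the aromatic 4-pyranone, erasing the transient C2 stereocentre.

**Step 8**
Reactants: 13 2-[3-(benzyloxy)-4,5-dimethoxyphenyl]-6,7,8-trimethoxy-4H-chromen-4-one
Product: 14 2-(3-hydroxy-4,5-dimethoxyphenyl)-6,7,8-trimethoxy-4H-chromen-4-one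
Conditions: H2 (1 atm), Pd/C (10 %), EtOAc/MeOH 1:1, rt, 2–4 h, monitored by TLC
Reagents that add atoms: none
Why: Catalytic hydrogenolysis of the benzyl aryl ether, under which the methyl ethers and the vinylogous-ester C2=C3 bond of the chromone are untouched at 1 atm and room temperature; the target has no stereocentre.

**Compound list**
1 | 2,3,4-trimethoxybenzaldehyde | COc1ccc(C=O)c(OC)c1OC | starting material
2 | 2,3,4-trimethoxyphenyl formate (aryl formate, not isolated) | COc1ccc(OC=O)c(OC)c1OC | intermediate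
3 | 2,3,4-trimethoxyphenol | COc1ccc(O)c(OC)c1OC | intermediate
4 | 2,3,4-trimethoxyphenyl acetate (aryl acetate, not isolated) | COc1ccc(OC(C)=O)c(OC)c1OC | intermediate
5 | 1-(2-hydroxy-3,4,5-trimethoxyphenyl)ethan-1-one | CC(=O)c1cc(OC)c(OC)c(OC)c1O | intermediate
6 | 5-bromovanillin (3-bromo-4-hydroxy-5-methoxybenzaldehyde) | COc1cc(C=O)cc(Br)c1O | starting material
7 | 3,4-dihydroxy-5-methoxybenzaldehyde | COc1cc(C=O)cc(O)c1O | intermediate
8 | 3-hydroxy-4,5-dimethoxybenzaldehyde | COc1cc(C=O)cc(O)c1OC | intermediate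
9 | 3-(benzyloxy)-4,5-dimethoxybenzaldehyde | COc1cc(C=O)cc(OCc2ccccc2)c1OC | intermediate
10 | 3-[3-(benzyloxy)-4,5-dimethoxyphenyl]-3-hydroxy-1-(2-hydroxy-3,4,5-trimethoxyphenyl)propan-1-one (aldol adduct, racemic, not isolated) | COc1cc(C(O)CC(=O)c2cc(OC)c(OC)c(OC)c2O)cc(OCc2ccccc2)c1OC | intermediate
11 | (E)-3-[3-(benzyloxy)-4,5-dimethoxyphenyl]-1-(2-hydroxy-3,4,5-trimethoxyphenyl)prop-2-en-1-one | COc1cc(/C=C/C(=O)c2cc(OC)c(OC)c(OC)c2O)cc(OCc2ccccc2)c1OC | intermediate
12 | 2-[3-(benzyloxy)-4,5-dimethoxyphenyl]-6,7,8-trimethoxy-2,3-dihydro-4H-chromen-4-one (flavanone, racemic, not isolated) | COc1cc(C2CC(=O)c3cc(OC)c(OC)c(OC)c3O2)cc(OCc2ccccc2)c1OC | intermediate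
13 | 2-[3-(benzyloxy)-4,5-dimethoxyphenyl]-6,7,8-trimethoxy-4H-chromen-4-one | COc1cc(-c2cc(=O)c3cc(OC)c(OC)c(OC)c3o2)cc(OCc2ccccc2)c1OC | intermediate
14 | 2-(3-hydroxy-4,5-dimethoxyphenyl)-6,7,8-trimethoxy-4H-chromen-4-one | COc1cc(-c2cc(=O)c3cc(OC)c(OC)c(OC)c3o2)cc(O)c1OC | target

**Totals**
Total step count: 8.
Longest linear sequence: 6 steps (6 → 7 → 8 → 9 → 11 → 13 → 14); the ring A branch 1 → 3 → 5 (2 steps) joins at step 6.

**Three steps most likely to fail, with fallbacks**

Step 3 (copper/hydroxide hydroxylation). The risks are the long reflux in strong base, partial reduction to vanillin and oxidative tarring of the catechol. The fallback sets out from 6 and comes back at 8, so it also bypasses step 4. Compound 6 is O-methylated (MeI, K2CO3, DMF, rt) to 3-bromo-4,5-dimethoxybenzaldehyde F1. Miyaura borylation (B2pin2, Pd(dppf)Cl2 3 mol %, KOAc, dioxane, 90 °C) then gives 3,4-dimethoxy-5-(4,4,5,5-tetramethyl-1,3,2-dioxaborolan-2-yl)benzaldehyde F2. Mild oxidation of the C–B bond (NaBO3·4H2O, THF/H2O, rt) delivers phenol 8 with the oxygen pattern fixed by the bromide position, with no regioselective alkylation needed.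

Step 4 (selective mono-methylation). The risks are over-methylation to 3,4,5-trimethoxybenzaldehyde and some 3-O-methyl isomer. The fallback sets out from 7 and comes back at 9, so it also replaces step 5. It reverses the order of alkylations and uses the opposite selectivity of the dianion. Compound 7 is treated with NaH (2.2 equiv) in DMSO at rt, then BnBr (1.0 equiv). The 4-phenoxide is delocalised into the para-formyl group and flanked on both sides, so the more nucleophilic 3-phenoxide is benzylated, giving 3-(benzyloxy)-4-hydroxy-5-methoxybenzaldehyde F3. Unselective methylation of the one remaining phenol (MeI, K2CO3, DMF, rt) then gives 9.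

Step 8 (hydrogenolysis). The risks are over-reduction of the chromone C2=C3 bond and poisoning of Pd/C by sulfur or iodine traces from step 7. The fallback sets out from 8 and comes back at 14, replacing benzyl by an acid-labile group so that no hydrogenation is needed.
- Phenol 8 is protected (MOMCl, iPr2NEt, CH2Cl2, 0 °C to rt) as 3,4-dimethoxy-5-(methoxymethoxy)benzaldehyde F4.
- Claisen–Schmidt condensation of F4 with 5 (KOH, EtOH, rt) passes through the racemic aldol adduct 3-hydroxy-1-(2-hydroxy-3,4,5-trimethoxyphenyl)-3-[3,4-dimethoxy-5-(methoxymethoxy)phenyl]propan-1-one F5 to the chalcone (E)-1-(2-hydroxy-3,4,5-trimethoxyphenyl)-3-[3,4-dimethoxy-5-(methoxymethoxy)phenyl]prop-2-en-1-one F6.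
- I2 (10 mol %) in DMSO at 130 °C cyclises F6 through the racemic flavanone 2-[3,4-dimethoxy-5-(methoxymethoxy)phenyl]-6,7,8-trimethoxy-2,3-dihydro-4H-chromen-4-one F7 to the flavone 2-[3,4-dimethoxy-5-(methoxymethoxy)phenyl]-6,7,8-trimethoxy-4H-chromen-4-one F8.
- 3 M HCl in MeOH at 50 °C removes the acetal to give 14. Any acetal already lost under the hot I2/DMSO conditions converges on 14 as well.

**Further compounds**
F1 | step 3 | 3-bromo-4,5-dimethoxybenzaldehyde | COc1cc(C=O)cc(Br)c1OC
F2 | step 3 | 3,4-dimethoxy-5-(4,4,5,5-tetramethyl-1,3,2-dioxaborolan-2-yl)benzaldehyde | COc1cc(C=O)cc(B2OC(C)(C)C(C)(C)O2)c1OC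
F3 | step 4 | 3-(benzyloxy)-4-hydroxy-5-methoxybenzaldehyde | COc1cc(C=O)cc(OCc2ccccc2)c1O
F4 | step 8 | 3,4-dimethoxy-5-(methoxymethoxy)benzaldehyde | COCOc1cc(C=O)cc(OC)c1OC
F5 | step 8 | 3-hydroxy-1-(2-hydroxy-3,4,5-trimethoxyphenyl)-3-[3,4-dimethoxy-5-(methoxymethoxy)phenyl]propan-1-one (racemic) | COCOc1cc(C(O)CC(=O)c2cc(OC)c(OC)c(OC)c2O)cc(OC)c1OC
F6 | step 8 | (E)-1-(2-hydroxy-3,4,5-trimethoxyphenyl)-3-[3,4-dimethoxy-5-(methoxymethoxy)phenyl]prop-2-en-1-one | COCOc1cc(/C=C/C(=O)c2cc(OC)c(OC)c(OC)c2O)cc(OC)c1OC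
F7 | step 8 | 2-[3,4-dimethoxy-5-(methoxymethoxy)phenyl]-6,7,8-trimethoxy-2,3-dihydro-4H-chromen-4-one (racemic) | COCOc1cc(C2CC(=O)c3cc(OC)c(OC)c(OC)c3O2)cc(OC)c1OC
F8 | step 8 | 2-[3,4-dimethoxy-5-(methoxymethoxy)phenyl]-6,7,8-trimethoxy-4H-chromen-4-one | COCOc1cc(-c2cc(=O)c3cc(OC)c(OC)c(OC)c3o2)cc(OC)c1OC
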